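**Retrosynthetic overview** (flavan unit: ring A benzo, ring B catechol, ring C pyran O1–C2–C3–C4–C4a–C8a; flavonol unit: ring D benzo, ring E pyranone, ring F catechol)

1. Target ← hydrogenolysis of its deca-benzyl ether; ring E is closed last (Baker–Venkataraman acylation, cyclodehydration) on an acyl group introduced at a C–Br handle of ring D.
2. The 2,3-trans-3,4-trans triad of ring C ← syn-hydroboration of a 4-aryl-4H-chromene anti to the C4 aryl group, so that C4 alone controls C3 and C2.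
3. Ring C ← one-atom ring expansion of the five-membered ring (O1, C3, C4, C4a, C8a) of a trans-2-aroyl-3-aryl-2,3-dihydrobenzofuran: reductive scission of C3–O1, re-closure of O1 on the C2 carbonyl, loss of water.
4. Feature that allows it: O1 is an aryl ether oxygen on C3, α to the C2 aryl ketone (a cyclic phenacyl ether, reductively labile); the freed phenol oxygen lies 1,5 to the C2 carbonyl; C4 is β to that carbonyl and cannot enolise.
5. Dihydrobenzofuran ← catalytic asymmetric [4+1] annulation (ortho-quinone methide + sulfonium ylide, sets C4) ← ortho-hydroxyalkylation of the ring A phenol with the ring D aldehyde. Ring order: temporary dihydrofuran, then ring C, then ring E.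

Key step: step 7

Remark: the target is read as a (2R,3S,4R), 2,3-trans-3,4-trans flavan-3-ol unit bonded through C4 to C5 of the flavonol; all ten hydroxyls are carried as benzyl ethers, and the five starting materials marked in the compound list are taken as purchasable.

Step 1
Reactants: 1 2,3-bis(benzyloxy)benzaldehyde
Product: 3 2,3-bis(benzyloxy)phenol, via aryl formate 2 (not isolated)
Conditions: mCPBA, CH2Cl2, 0 → 25 °C; then K2CO3 (cat.), MeOH
Reagents that add atoms: 3-chloroperoxybenzoic acid, OOC(=O)c1cccc(Cl)c1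
Why: Dakin-type Baeyer–Villiger oxidation, in which the electron-rich aryl group migrates in the peracid adduct and mild methanolysis of the formate frees the phenol; no stereocenter is formed.

Step 2
Reactants: 4 3,4,5-tris(benzyloxy)benzaldehyde
Product: 5 3,4,5-tris(benzyloxy)-2-bromobenzaldehyde
Conditions: NBS, MeCN, 25 °C, dark
Reagents that add atoms: N-bromosuccinimide, BrN1C(=O)CCC1=O
Why: electrophilic aromatic bromination at the only free ring positions (C2 and C6 are equivalent), activated ortho and para by benzyloxy groups; the first bromine and the formyl group should prevent a second substitution.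

Step 3
Reactants: 3 2,3-bis(benzyloxy)phenol; 5 3,4,5-tris(benzyloxy)-2-bromobenzaldehyde
Product: 7 rac-2,3-bis(benzyloxy)-6-{hydroxy[3,4,5-tris(benzyloxy)-2-bromophenyl]methyl}phenol, via magnesium phenoxide 6 (not isolated)
Conditions: EtMgBr (1.0 equiv), Et2O, 0 °C; solvent change to PhMe; then 5, 25 → 60 °C; aq NH4Cl
Reagents that add atoms: none
Why: ortho-selective hydroxyalkylation of a bromomagnesium phenoxide by an aromatic aldehyde through a six-membered Mg-chelated transition state; C6 is the only free ortho position, and the racemic carbinol carbon does not matter because it is made planar in step 6.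

Step 4
Reactants: 7 rac-ortho-hydroxybenzhydrol
Product: 8 rac-2,3-bis(benzyloxy)-6-{(4-methylbenzenesulfonyl)[3,4,5-tris(benzyloxy)-2-bromophenyl]methyl}phenol
Conditions: p-TolSO2H (1.5 equiv), CH2Cl2, 25 °C
Reagents that add atoms: 4-methylbenzenesulfinic acid, Cc1ccc(cc1)S(=O)O
Why: acid-promoted loss of water gives the ortho-quinone methide, which the sulfinate traps by conjugate addition at sulfur to give a storable sulfone that releases the same quinone methide with base.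

Step 5
Reactants: 9 1-[3,4-bis(benzyloxy)phenyl]-2-bromoethan-1-one
Product: 10 {2-[3,4-bis(benzyloxy)phenyl]-2-oxoethyl}dimethylsulfonium bromide
Conditions: Me2S, acetone, 25 °C
Reagents that add atoms: dimethyl sulfide, CSC
Why: SN2 alkylation of the sulfide by the α-bromo ketone (quaternisation at sulfur) gives the sulfonium salt, the ylide precursor.

Step 6
Reactants: 8 rac-sulfone; 10 sulfonium bromide
Product: 13 [(2R,3S)-6,7-bis(benzyloxy)-3-[3,4,5-tris(benzyloxy)-2-bromophenyl]-2,3-dihydro-1-benzofuran-2-yl][3,4-bis(benzyloxy)phenyl]methanone, via ortho-quinone methide 11 (not isolated), via sulfonium ylide 12 (not isolated)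
Conditions: Cs2CO3 (2.5 equiv), chiral bis-urea hydrogen-bond donor from threo-1,2-diphenylethane-1,2-diamine carrying 3,5-bis(trifluoromethyl)phenyl groups (10 mol %; the enantiomer that delivers 3S is used), CH2Cl2, −20 °C
Reagents that add atoms: none
Why: formal [4+1] annulation of a sulfur ylide with an ortho-quinone methide generated in the flask: conjugate addition of the ylide carbon to the methide carbon, then 5-exo-tet displacement of dimethyl sulfide by the phenoxide; the catalyst should select the face of 11 (3S), and the 2,3-trans isomer is the thermodynamic one because C2 is epimerisable next to the ketone.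

Step 7
Reactants: 13 trans-2-aroyl-3-aryl-2,3-dihydrobenzofuran
Product: 16 (4S)-7,8-bis(benzyloxy)-2-[3,4-bis(benzyloxy)phenyl]-4-[3,4,5-tris(benzyloxy)-2-bromophenyl]-4H-chromene, via hydroxy ketone 14 (not isolated), via lactol 15 (not isolated)
Conditions: Zn dust (10 equiv), AcOH–THF (2:1), 25 °C then 50 °C
Reagents that add atoms: none
Why: Zinc transfers two electrons to the aryl ketone of 13, the ketyl expels the α-aryloxy group so that the C3–O1 bond of the five-membered ring breaks, protonation gives hydroxy ketone 14, its phenol oxygen O1 adds to the C2 carbonyl to give lactol 15, and acetic acid dehydrates 15 toward C3 to enol ether 16. The closest known reaction types are the Zn/AcOH removal of phenacyl groups from phenols (reductive cleavage of α-aryloxy ketones) and the acid-catalysed cyclodehydration of 3-(2-hydroxyaryl)-1,3-diarylpropan-1-ones to 2,4-diaryl-4H-chromenes. Ring C is closed by 6-exo-trig hemiketalisation of O1 on C2 followed by E1 loss of water, so the ring (O1, C3, C4, C4a, C8a) is enlarged by the atom C2. No new stereocenter remains in 16: C4 keeps its configuration because it is β to the carbonyl, is never enolised and takes part in no bond change, and the C2 stereocenter of 13 is erased on purpose. The step needs chemoselective cleavage of the one C–O bond α to a ketone (benzyl ethers and the aryl bromide should be inert to Zn/AcOH at this temperature) and regioselective dehydration, which is secured because C3 carries the only β-hydrogens of the lactol carbon.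

Step 8
Reactants: 16 4-aryl-4H-chromene
Product: 18 (2R,3S,4S)-7,8-bis(benzyloxy)-2-[3,4-bis(benzyloxy)phenyl]-4-[3,4,5-tris(benzyloxy)-2-bromophenyl]-3,4-dihydro-2H-chromen-3-ol, via alkylborane 17 (not isolated)
Conditions: BH3·THF (3 equiv), THF, 0 → 25 °C; then aq NaOH, H2O2, 0 °C
Reagents that add atoms: hydrogen peroxide, OO
Why: hydroboration–oxidation of a cyclic enol ether: boron goes to C3 (β to O1 and to the 2-aryl group), H and B add syn on the face opposite the pseudo-axial C4 aryl group, and oxidation with retention should give the 2,3-trans-3,4-trans alcohol (C3 and C2 set by C4).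

Step 9
Reactants: 18 flavan-3-ol
Product: 19 (2R,3S,4S)-3,7,8-tris(benzyloxy)-2-[3,4-bis(benzyloxy)phenyl]-4-[3,4,5-tris(benzyloxy)-2-bromophenyl]-3,4-dihydro-2H-chromene
Conditions: NaH, BnBr, Bu4NI (cat.), DMF, 0 → 25 °C
Reagents that add atoms: benzyl bromide, BrCc1ccccc1
Why: Williamson etherification of the secondary alkoxide; no stereocenter is touched, and the ether leaves in the final hydrogenolysis.

Step 10
Reactants: 19 aryl bromide; 20 2-(benzyloxy)-N-methoxy-N-methylacetamide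
Product: 22 2-(benzyloxy)-1-{2,3,4-tris(benzyloxy)-6-[(2R,3S,4R)-3,7,8-tris(benzyloxy)-2-[3,4-bis(benzyloxy)phenyl]-3,4-dihydro-2H-chromen-4-yl]phenyl}ethan-1-one, via aryllithium 21 (not isolated)
Conditions: n-BuLi (1.1 equiv), THF, −78 °C, 5 min; then 20, −78 → 0 °C; aq NH4Cl
Reagents that add atoms: none
Why: bromine–lithium exchange is faster than deprotonation at −78 °C, and the aryllithium adds once to the Weinreb amide through the stable chelated tetrahedral adduct (Weinreb ketone synthesis); the descriptor at C4 changes to R only because bromine is replaced.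

Step 11
Reactants: 22 aryl ketone
Product: 23 2-(benzyloxy)-1-{3,4-bis(benzyloxy)-2-hydroxy-6-[(2R,3S,4R)-3,7,8-tris(benzyloxy)-2-[3,4-bis(benzyloxy)phenyl]-3,4-dihydro-2H-chromen-4-yl]phenyl}ethan-1-one
Conditions: MgBr2·OEt2 (3 equiv), PhMe–Et2O, 60 °C
Reagents that add atoms: none
Why: chelation-controlled debenzylation: magnesium bridges the ketone oxygen and the one aryl ether oxygen ortho to it, bromide attacks that benzylic carbon, and the non-chelated aryl and alkyl benzyl ethers should stay.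

Step 12
Reactants: 23 ortho-hydroxyaryl ketone; 24 3,4-bis(benzyloxy)benzoyl chloride
Product: 26 2-(benzyloxy)-1-[3,4-bis(benzyloxy)phenyl]-3-{3,4-bis(benzyloxy)-2-hydroxy-6-[(2R,3S,4R)-3,7,8-tris(benzyloxy)-2-[3,4-bis(benzyloxy)phenyl]-3,4-dihydro-2H-chromen-4-yl]phenyl}propane-1,3-dione, via dilithium enolate 25 (not isolated)
Conditions: LiN(SiMe3)2 (3.5 equiv), THF, −78 → −20 °C; then 24, −78 → 25 °C; aq HCl
Reagents that add atoms: none
Why: Baker–Venkataraman-type aroylation: the phenoxide–enolate dianion is acylated at carbon (any O-aroyl ester rearranges under the excess base) to the 1,3-diketone; the new carbon between the carbonyls is formed as a mixture and becomes sp2 in step 13.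

Step 13
Reactants: 26 1,3-diketone
Product: 27 3,7,8-tris(benzyloxy)-2-[3,4-bis(benzyloxy)phenyl]-5-{(2R,3S,4R)-3,7,8-tris(benzyloxy)-2-[3,4-bis(benzyloxy)phenyl]-3,4-dihydro-2H-chromen-4-yl}-4H-chromen-4-one
Conditions: p-TsOH·H2O (cat.), PhMe, 4 Å molecular sieves, 70 °C
Reagents that add atoms: none
Why: acid-catalysed cyclodehydration of the 2-hydroxyaryl 1,3-diketone (6-exo-trig hemiketal, then loss of water) closes ring E as in the Baker–Venkataraman flavone synthesis and gives the 3-benzyloxyflavone directly.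

Step 14
Reactants: 27 deca-benzyl ether
Product: 28 2-(3,4-dihydroxyphenyl)-5-[(2R,3S,4R)-2-(3,4-dihydroxyphenyl)-3,7,8-trihydroxy-3,4-dihydro-2H-chromen-4-yl]-3,7,8-trihydroxy-4H-chromen-4-one
Conditions: H2 (1 atm), Pd(OH)2/C, THF–MeOH, 25 °C
Reagents that add atoms: none
Why: hydrogenolysis of the ten benzyl ethers under neutral conditions; the benzylic C2–O1 bond of ring C, the diarylmethine C4–H and the enone of ring E are expected to survive, as in standard flavan-3-ol and flavonol deprotections.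

**Compound list**

1 | 2,3-bis(benzyloxy)benzaldehyde | O=Cc1cccc(OCc2ccccc2)c1OCc1ccccc1 | starting material
2 | 2,3-bis(benzyloxy)phenyl formate | O=COc1cccc(OCc2ccccc2)c1OCc1ccccc1 | intermediate
3 | 2,3-bis(benzyloxy)phenol | Oc1cccc(OCc2ccccc2)c1OCc1ccccc1 | intermediate
4 | 3,4,5-tris(benzyloxy)benzaldehyde | O=Cc1cc(OCc2ccccc2)c(OCc2ccccc2)c(OCc2ccccc2)c1 | starting material
5 | 3,4,5-tris(benzyloxy)-2-bromobenzaldehyde | O=Cc1cc(OCc2ccccc2)c(OCc2ccccc2)c(OCc2ccccc2)c1Br | intermediate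
6 | bromomagnesium 2,3-bis(benzyloxy)phenoxide | Br[Mg]Oc1cccc(OCc2ccccc2)c1OCc1ccccc1 | intermediate
7 | rac-2,3-bis(benzyloxy)-6-{hydroxy[3,4,5-tris(benzyloxy)-2-bromophenyl]methyl}phenol | OC(c1ccc(OCc2ccccc2)c(OCc2ccccc2)c1O)c1cc(OCc2ccccc2)c(OCc2ccccc2)c(OCc2ccccc2)c1Br | intermediate
8 | rac-2,3-bis(benzyloxy)-6-{(4-methylbenzenesulfonyl)[3,4,5-tris(benzyloxy)-2-bromophenyl]methyl}phenol | Cc1ccc(cc1)S(=O)(=O)C(c1ccc(OCc2ccccc2)c(OCc2ccccc2)c1O)c1cc(OCc2ccccc2)c(OCc2ccccc2)c(OCc2ccccc2)c1Br | intermediate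
9 | 1-[3,4-bis(benzyloxy)phenyl]-2-bromoethan-1-one | O=C(CBr)c1ccc(OCc2ccccc2)c(OCc2ccccc2)c1 | starting material
10 | {2-[3,4-bis(benzyloxy)phenyl]-2-oxoethyl}dimethylsulfonium bromide | C[S+](C)CC(=O)c1ccc(OCc2ccccc2)c(OCc2ccccc2)c1.[Br-] | intermediate
11 | 2,3-bis(benzyloxy)-6-{[3,4,5-tris(benzyloxy)-2-bromophenyl]methylidene}cyclohexa-2,4-dien-1-one | O=C1C(OCc2ccccc2)=C(OCc2ccccc2)C=CC1=Cc1cc(OCc2ccccc2)c(OCc2ccccc2)c(OCc2ccccc2)c1Br | intermediate
12 | dimethylsulfonium 2-[3,4-bis(benzyloxy)phenyl]-2-oxoethylide | C[S+](C)[CH-]C(=O)c1ccc(OCc2ccccc2)c(OCc2ccccc2)c1 | intermediate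
13 | [(2R,3S)-6,7-bis(benzyloxy)-3-[3,4,5-tris(benzyloxy)-2-bromophenyl]-2,3-dihydro-1-benzofuran-2-yl][3,4-bis(benzyloxy)phenyl]methanone | Brc1c(OCc2ccccc2)c(OCc2ccccc2)c(OCc2ccccc2)cc1[C@@H]1c2ccc(OCc3ccccc3)c(OCc3ccccc3)c2O[C@H]1C(=O)c1ccc(OCc2ccccc2)c(OCc2ccccc2)c1 | intermediate
14 | (3S)-1-[3,4-bis(benzyloxy)phenyl]-3-[3,4-bis(benzyloxy)-2-hydroxyphenyl]-3-[3,4,5-tris(benzyloxy)-2-bromophenyl]propan-1-one | Brc1c(OCc2ccccc2)c(OCc2ccccc2)c(OCc2ccccc2)cc1[C@@H](CC(=O)c1ccc(OCc2ccccc2)c(OCc2ccccc2)c1)c1ccc(OCc2ccccc2)c(OCc2ccccc2)c1O | intermediate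
15 | (4S)-7,8-bis(benzyloxy)-2-[3,4-bis(benzyloxy)phenyl]-4-[3,4,5-tris(benzyloxy)-2-bromophenyl]-3,4-dihydro-2H-chromen-2-ol (both C2 epimers) | Brc1c(OCc2ccccc2)c(OCc2ccccc2)c(OCc2ccccc2)cc1[C@@H]1c2ccc(OCc3ccccc3)c(OCc3ccccc3)c2OC(O)(c2ccc(OCc3ccccc3)c(OCc3ccccc3)c2)C1 | intermediate
16 | (4S)-7,8-bis(benzyloxy)-2-[3,4-bis(benzyloxy)phenyl]-4-[3,4,5-tris(benzyloxy)-2-bromophenyl]-4H-chromene | Brc1c(OCc2ccccc2)c(OCc2ccccc2)c(OCc2ccccc2)cc1[C@@H]1c2ccc(OCc3ccccc3)c(OCc3ccccc3)c2OC(c2ccc(OCc3ccccc3)c(OCc3ccccc3)c2)=C1 | intermediate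
17 | [(2S,3S,4S)-7,8-bis(benzyloxy)-2-[3,4-bis(benzyloxy)phenyl]-4-[3,4,5-tris(benzyloxy)-2-bromophenyl]-3,4-dihydro-2H-chromen-3-yl]borane | Brc1c(OCc2ccccc2)c(OCc2ccccc2)c(OCc2ccccc2)cc1[C@@H]1c2ccc(OCc3ccccc3)c(OCc3ccccc3)c2O[C@H](c2ccc(OCc3ccccc3)c(OCc3ccccc3)c2)[C@H]1B | intermediate
18 | (2R,3S,4S)-7,8-bis(benzyloxy)-2-[3,4-bis(benzyloxy)phenyl]-4-[3,4,5-tris(benzyloxy)-2-bromophenyl]-3,4-dihydro-2H-chromen-3-ol | Brc1c(OCc2ccccc2)c(OCc2ccccc2)c(OCc2ccccc2)cc1[C@@H]1c2ccc(OCc3ccccc3)c(OCc3ccccc3)c2O[C@H](c2ccc(OCc3ccccc3)c(OCc3ccccc3)c2)[C@H]1O | intermediate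
19 | (2R,3S,4S)-3,7,8-tris(benzyloxy)-2-[3,4-bis(benzyloxy)phenyl]-4-[3,4,5-tris(benzyloxy)-2-bromophenyl]-3,4-dihydro-2H-chromene | Brc1c(OCc2ccccc2)c(OCc2ccccc2)c(OCc2ccccc2)cc1[C@@H]1c2ccc(OCc3ccccc3)c(OCc3ccccc3)c2O[C@H](c2ccc(OCc3ccccc3)c(OCc3ccccc3)c2)[C@H]1OCc1ccccc1 | intermediate
20 | 2-(benzyloxy)-N-methoxy-N-methylacetamide | CON(C)C(=O)COCc1ccccc1 | starting material
21 | {2,3,4-tris(benzyloxy)-6-[(2R,3S,4R)-3,7,8-tris(benzyloxy)-2-[3,4-bis(benzyloxy)phenyl]-3,4-dihydro-2H-chromen-4-yl]phenyl}lithium | [Li]c1c(OCc2ccccc2)c(OCc2ccccc2)c(OCc2ccccc2)cc1[C@@H]1c2ccc(OCc3ccccc3)c(OCc3ccccc3)c2O[C@H](c2ccc(OCc3ccccc3)c(OCc3ccccc3)c2)[C@H]1OCc1ccccc1 | intermediate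
22 | 2-(benzyloxy)-1-{2,3,4-tris(benzyloxy)-6-[(2R,3S,4R)-3,7,8-tris(benzyloxy)-2-[3,4-bis(benzyloxy)phenyl]-3,4-dihydro-2H-chromen-4-yl]phenyl}ethan-1-one | O=C(COCc1ccccc1)c1c(OCc2ccccc2)c(OCc2ccccc2)c(OCc2ccccc2)cc1[C@@H]1c2ccc(OCc3ccccc3)c(OCc3ccccc3)c2O[C@H](c2ccc(OCc3ccccc3)c(OCc3ccccc3)c2)[C@H]1OCc1ccccc1 | intermediate
23 | 2-(benzyloxy)-1-{3,4-bis(benzyloxy)-2-hydroxy-6-[(2R,3S,4R)-3,7,8-tris(benzyloxy)-2-[3,4-bis(benzyloxy)phenyl]-3,4-dihydro-2H-chromen-4-yl]phenyl}ethan-1-one | O=C(COCc1ccccc1)c1c(O)c(OCc2ccccc2)c(OCc2ccccc2)cc1[C@@H]1c2ccc(OCc3ccccc3)c(OCc3ccccc3)c2O[C@H](c2ccc(OCc3ccccc3)c(OCc3ccccc3)c2)[C@H]1OCc1ccccc1 | intermediate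
24 | 3,4-bis(benzyloxy)benzoyl chloride | O=C(Cl)c1ccc(OCc2ccccc2)c(OCc2ccccc2)c1 | starting material
25 | dilithium enolate-phenoxide of 23 | [Li+].[Li+].[O-]C(=COCc1ccccc1)c1c([O-])c(OCc2ccccc2)c(OCc2ccccc2)cc1[C@@H]1c2ccc(OCc3ccccc3)c(OCc3ccccc3)c2O[C@H](c2ccc(OCc3ccccc3)c(OCc3ccccc3)c2)[C@H]1OCc1ccccc1 | intermediate
26 | 2-(benzyloxy)-1-[3,4-bis(benzyloxy)phenyl]-3-{3,4-bis(benzyloxy)-2-hydroxy-6-[(2R,3S,4R)-3,7,8-tris(benzyloxy)-2-[3,4-bis(benzyloxy)phenyl]-3,4-dihydro-2H-chromen-4-yl]phenyl}propane-1,3-dione (mixture at C2 of the dione) | O=C(c1ccc(OCc2ccccc2)c(OCc2ccccc2)c1)C(OCc1ccccc1)C(=O)c1c(O)c(OCc2ccccc2)c(OCc2ccccc2)cc1[C@@H]1c2ccc(OCc3ccccc3)c(OCc3ccccc3)c2O[C@H](c2ccc(OCc3ccccc3)c(OCc3ccccc3)c2)[C@H]1OCc1ccccc1 | intermediate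
27 | 3,7,8-tris(benzyloxy)-2-[3,4-bis(benzyloxy)phenyl]-5-{(2R,3S,4R)-3,7,8-tris(benzyloxy)-2-[3,4-bis(benzyloxy)phenyl]-3,4-dihydro-2H-chromen-4-yl}-4H-chromen-4-one | O=c1c(OCc5ccccc5)c(-c2ccc(OCc5ccccc5)c(OCc5ccccc5)c2)oc2c(OCc5ccccc5)c(OCc5ccccc5)cc([C@@H]3c4ccc(OCc5ccccc5)c(OCc5ccccc5)c4O[C@H](c4ccc(OCc5ccccc5)c(OCc5ccccc5)c4)[C@H]3OCc5ccccc5)c12 | intermediate
28 | 2-(3,4-dihydroxyphenyl)-5-[(2R,3S,4R)-2-(3,4-dihydroxyphenyl)-3,7,8-trihydroxy-3,4-dihydro-2H-chromen-4-yl]-3,7,8-trihydroxy-4H-chromen-4-one | O=c1c(O)c(-c2ccc(O)c(O)c2)oc2c(O)c(O)cc([C@@H]3c4ccc(O)c(O)c4O[C@H](c4ccc(O)c(O)c4)[C@H]3O)c12 | target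

**Totals**

Total step count: 14. Longest linear sequence: 12 steps (from 1 or from 4 to 28; steps 2 and 5 are side branches).

**Three steps most likely to fail**

Step 6. The catalyst may discriminate poorly between the faces of the hindered, ortho-bromoaryl-substituted quinone methide, so that C3 of 13 is formed with low enantiomeric purity. Fallback: setting out from 8 and 10, the annulation would be run with Cs2CO3 alone, which should give racemic trans material, that is 13 together with its enantiomer [(2S,3R)-6,7-bis(benzyloxy)-3-[3,4,5-tris(benzyloxy)-2-bromophenyl]-2,3-dihydro-1-benzofuran-2-yl][3,4-bis(benzyloxy)phenyl]methanone F1. The two would be separated by preparative chromatography on a chiral stationary phase (resolution instead of asymmetric catalysis), F1 discarded, and the route rejoined at 13.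

Step 10. Proton transfer to the hindered aryllithium (from the neighbouring C4–H or from benzylic CH2 groups, followed by ether rearrangement) may compete with acylation. Fallback: setting out from 19, Stille coupling with tributyl(1-ethoxyvinyl)stannane (Pd(PPh3)4, PhMe, 100 °C) would give the 1-ethoxyvinyl arene F2. Brief treatment with dilute HCl in THF would give the methyl ketone 1-{2,3,4-tris(benzyloxy)-6-[(2R,3S,4R)-3,7,8-tris(benzyloxy)-2-[3,4-bis(benzyloxy)phenyl]-3,4-dihydro-2H-chromen-4-yl]phenyl}ethan-1-one F3. Its lithium enolate (LiN(SiMe3)2, −78 °C) would be hydroxylated with 2-(benzenesulfonyl)-3-phenyloxaziridine to the α-hydroxy ketone F4, and O-benzylation (BnBr, Ag2O) would return the route at 22.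

Step 3. Addition of the magnesium phenoxide to the deactivated, ortho-substituted aldehyde may be slow, and ionisation of the product followed by a second arylation (triarylmethane formation) may take over. Fallback: setting out from 3, the phenol would be protected as its 2-(trimethylsilyl)ethoxymethyl ether F5 (SEMCl, i-Pr2NEt). Directed ortho-lithiation (n-BuLi, TMEDA, Et2O, 0 °C) would give the aryllithium F6, and addition to 5 at −78 °C the protected benzhydrol F7. Fluoride (Bu4NF, THF, 60 °C) would remove the protecting group without acid and return the route at 7.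

**Further compounds**

F1 | step 6 | [(2S,3R)-6,7-bis(benzyloxy)-3-[3,4,5-tris(benzyloxy)-2-bromophenyl]-2,3-dihydro-1-benzofuran-2-yl][3,4-bis(benzyloxy)phenyl]methanone | Brc1c(OCc2ccccc2)c(OCc2ccccc2)c(OCc2ccccc2)cc1[C@H]1c2ccc(OCc3ccccc3)c(OCc3ccccc3)c2O[C@@H]1C(=O)c1ccc(OCc2ccccc2)c(OCc2ccccc2)c1
F2 | step 10 | (2R,3S,4R)-3,7,8-tris(benzyloxy)-2-[3,4-bis(benzyloxy)phenyl]-4-[3,4,5-tris(benzyloxy)-2-(1-ethoxyethenyl)phenyl]-3,4-dihydro-2H-chromene | C=C(OCC)c1c(OCc2ccccc2)c(OCc2ccccc2)c(OCc2ccccc2)cc1[C@@H]1c2ccc(OCc3ccccc3)c(OCc3ccccc3)c2O[C@H](c2ccc(OCc3ccccc3)c(OCc3ccccc3)c2)[C@H]1OCc1ccccc1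
F3 | step 10 | 1-{2,3,4-tris(benzyloxy)-6-[(2R,3S,4R)-3,7,8-tris(benzyloxy)-2-[3,4-bis(benzyloxy)phenyl]-3,4-dihydro-2H-chromen-4-yl]phenyl}ethan-1-one | CC(=O)c1c(OCc2ccccc2)c(OCc2ccccc2)c(OCc2ccccc2)cc1[C@@H]1c2ccc(OCc3ccccc3)c(OCc3ccccc3)c2O[C@H](c2ccc(OCc3ccccc3)c(OCc3ccccc3)c2)[C@H]1OCc1ccccc1
F4 | step 10 | 2-hydroxy-1-{2,3,4-tris(benzyloxy)-6-[(2R,3S,4R)-3,7,8-tris(benzyloxy)-2-[3,4-bis(benzyloxy)phenyl]-3,4-dihydro-2H-chromen-4-yl]phenyl}ethan-1-one | O=C(CO)c1c(OCc2ccccc2)c(OCc2ccccc2)c(OCc2ccccc2)cc1[C@@H]1c2ccc(OCc3ccccc3)c(OCc3ccccc3)c2O[C@H](c2ccc(OCc3ccccc3)c(OCc3ccccc3)c2)[C@H]1OCc1ccccc1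
F5 | step 3 | {2-[(2,3-bis(benzyloxy)phenoxy)methoxy]ethyl}trimethylsilane | C[Si](C)(C)CCOCOc1cccc(OCc2ccccc2)c1OCc1ccccc1
F6 | step 3 | [3,4-bis(benzyloxy)-2-{[2-(trimethylsilyl)ethoxy]methoxy}phenyl]lithium | [Li]c1ccc(OCc2ccccc2)c(OCc2ccccc2)c1OCOCC[Si](C)(C)C
F7 | step 3 | rac-[3,4-bis(benzyloxy)-2-{[2-(trimethylsilyl)ethoxy]methoxy}phenyl][3,4,5-tris(benzyloxy)-2-bromophenyl]methanol | OC(c1ccc(OCc2ccccc2)c(OCc2ccccc2)c1OCOCC[Si](C)(C)C)c1cc(OCc2ccccc2)c(OCc2ccccc2)c(OCc2ccccc2)c1Br
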